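I decided to follow one molecule of X through each flask and ask for its chance of still being X at 45 min, as the larch question is about that chance.

the same everywhere: G 0.200 mM

| charge | X | time |
|---|---|---|
| cedar | 100 mM |  |
| elm | 150 mM |  |
| larch | 240 mM | 45 min |

| run | time / min | [X] / mM |
|---|---|---|
| cedar run | 2.0 | 82.3 |
| cedar run | 6.1 | 57.3 |
| cedar run | 12 | 35.1 |
| cedar run | 18 | 23.4 |
| cedar run | 26 | 15.1 |
| cedar run | 35 | 11.6 |
| cedar run | 45 | 5.6 |
| elm run | 2.0 | 126.6 |
| elm run | 6.1 | 89.7 |
| elm run | 12 | 56.3 |
| elm run | 18 | 36.0 |
| elm run | 26 | 22.1 |
| elm run | 35 | 13.6 |
| elm run | 45 | 9.0 |

(standard deviation of a reading: 0.8 mM)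

- the power of [X] that the first rate follows, about the charge of the cedar run; measure it at two percent of X made into L (one fixed amount of L, the same in the runs compared)
- X in the larch run at 45 min, as a share of the X charged

- Overall: X -> L, with G as catalyst.
- Constant volume, constant temperature.
- The analysis sees a species whether free or bound.
- An order is taken over about fifteen percent of the charge, up and down.

I first went through what an error in each number would do to the larch share. The charge seemed to count for little: by the last readings cedar kept 5.60% of its X and elm, with 1.50 times the charge, kept 6.00%, a shift of 7.14% of itself. The last elm reading counted for more, since one standard deviation of 0.8 mM on its 9.0 mM moves that share by 8.89% of itself, which is more than the shift between the runs. The earlier readings did not enter this share at all.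

So the number to know well was a mean over the whole run. Elm gave 0.0625 min⁻¹ as its leaving constant, the natural logarithm of the charge over the X left, divided by the time, an apparent first-order constant, and cedar gave 0.0641 min⁻¹. I took elm's, its charge standing nearer to larch's, and so committed to 6.00% for larch.

The forecast gave 0.67 for the order and 8.5% for larch, higher than my share, on its reading of “mild product inhibition on top of saturation”.

The flask gave an order of 0.78 and left 6.57% of the larch X at 45 min, while the elm rate stood at 1.3 times the cedar rate where the same amount of L had been made. The steps were these:

    G + X ⇌ GX, settled at all times (93.10 M⁻¹)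
    GX + X ⇌ GX2, settled at all times (5.310 M⁻¹)
    GX2 → L + GX (121.2 min⁻¹)
    GX → Vy + X (0.04518 min⁻¹)
    X → Ju (0.01560 min⁻¹)

Larch's leaving constant came to 0.0605 min⁻¹, a gap of 0.00200 min⁻¹ from the 0.0625 min⁻¹ read from the last elm reading, and one standard deviation on that reading moves the elm constant by about as much, 0.00198 min⁻¹. Put on the cedar charge, it leaves 6.57 mM of X at 45 min, against a cedar reading of 5.6 mM.

The numbers in the tables are calculated from invented constants, and the scatter is random.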